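**Retrosynthetic overview**
1. The last operations remove the protecting groups (three benzyl ethers, one silyl ether). Before that, the two aryl ester (depside) bonds are cut. In the forward direction A + B are joined first, then AB + C.
2. All three rings come from one building block, methyl 2,4-dihydroxy-3,5,6-trimethylbenzoate. Ring A is its di-O-benzyl acid, ring B its allyl ester with a free 4-OH, and ring C its decarboxylated resorcinol silylated at the less hindered OH.
3. The building block comes from aromatisation of methyl 3,5,6-trimethyl-2,4-dioxocyclohexane-1-carboxylate.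
4. Key disconnection: intermolecular Michael addition of dimethyl malonate to (E)-4-methylhex-4-en-3-one forms the C1–C6 bond, and a Claisen ring closure in the same pot forms C2–C3.
5. The enone comes from a directed aldol of pentan-3-one with acetaldehyde. The carbocycle is therefore built once, on scale, and then divided into the A, B and C units.

Assumption: the target has no stereocentre and no configurationally stable axis, so it is achiral and no step needs stereocontrol.

**Step 1**
Reactants: 1 pentan-3-one; 2 acetaldehyde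
Product: 4 5-hydroxy-4-methylhexan-3-one (racemic syn/anti mixture), via lithium pent-2-en-3-olate 3 (not isolated)
Conditions: LiN(iPr)2 (1.05 equiv), THF, −78 °C; then MeCHO (1.2 equiv), −78 °C, 15 min; AcOH quench
Reagents that add atoms: none
Why: In this directed crossed aldol addition the preformed lithium enolate of the symmetrical ketone (only one regioisomer is possible) adds to the aldehyde faster than proton transfer at −78 °C, and the two new stereocentres form as a racemic syn/anti mixture that does not matter because both are destroyed in steps 2 to 4.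

**Step 2**
Reactants: 4 5-hydroxy-4-methylhexan-3-one
Product: 6 (E)-4-methylhex-4-en-3-one, via 3-methyl-4-oxohexan-2-yl methanesulfonate 5 (not isolated)
Conditions: MsCl (1.2 equiv), Et3N (3 equiv), CH2Cl2, 0 °C to rt
Reagents that add atoms: none
Why: Mesylation followed by E1cB elimination of the β-mesyloxy ketone completes the aldol condensation without retro-aldol and gives the more stable tiglyl-type E enone, whose geometry is lost again in step 3.

**Step 3 (key step)**
Reactants: 6 (E)-4-methylhex-4-en-3-one; 7 dimethyl malonate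
Product: 9 methyl 3,5,6-trimethyl-2,4-dioxocyclohexane-1-carboxylate (diastereomer/enol mixture), via Michael adduct dimethyl 2-(3-methyl-4-oxohexan-2-yl)propanedioate 8 (not isolated)
Conditions: NaOMe (1.1 equiv), MeOH, reflux, 20 h; then aq. HCl to pH 2
Reagents that add atoms: none
Why: Intermolecular Michael addition of sodium dimethyl malonate to the β-carbon of 6 forms the C1–C6 bond, the ethyl-ketone enolate of 8 then closes the six-membered ring on one ester by an intramolecular Claisen (Dieckmann-type) condensation whose product is removed irreversibly as the stabilised β-dicarbonyl anion and so pulls the reversible Michael step forward, and the four stereocentres form as a mixture that is erased in step 4.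

**Step 4**
Reactants: 9 methyl 3,5,6-trimethyl-2,4-dioxocyclohexane-1-carboxylate
Product: 11 methyl 2,4-dihydroxy-3,5,6-trimethylbenzoate, via methyl 3-bromo-3,5,6-trimethyl-2,4-dioxocyclohexane-1-carboxylate 10 (not isolated)
Conditions: Br2 (1.0 equiv), AcOH, 15–20 °C, dropwise; then 80 °C, 2 h
Reagents that add atoms: none
Why: In this halogenation–dehydrohalogenation aromatisation the enolised 1,3-dione consumes all the bromine in the cold, heating then expels HBr and tautomerisation gives the resorcylate, and the product has no free ring position that could be over-brominated.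

**Step 5**
Reactants: 11 methyl 2,4-dihydroxy-3,5,6-trimethylbenzoate
Product: 13 2,4-dihydroxy-3,5,6-trimethylbenzoic acid, via 2,4-dihydroxy-3,5,6-trimethylbenzoylium hydrogen sulfate 12 (not isolated)
Conditions: conc. H2SO4, 0 °C to rt, 6 h; poured onto ice, filtered cold
Reagents that add atoms: water, O
Why: Unimolecular acid-catalysed acyl–oxygen cleavage (the AAc1 mechanism typical of mesitoate-type esters) avoids the blocked tetrahedral pathway by ionising the di-ortho-substituted, electron-rich ester to its acylium ion, which ice water captures as the acid at a temperature too low for decarboxylation.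

**Step 6**
Reactants: 13 2,4-dihydroxy-3,5,6-trimethylbenzoic acid
Product: 14 allyl 2,4-dihydroxy-3,5,6-trimethylbenzoate (ring B unit)
Conditions: allyl bromide (1.1 equiv), KHCO3 (1.2 equiv), DMF, rt, 16 h
Reagents that add atoms: allyl bromide, C=CCBr
Why: In this SN2 O-alkylation the hydrogen carbonate ionises only the carboxylic acid and not the phenols, and the reaction takes place at the allyl carbon, so hindrance at the carbonyl carbon is irrelevant.

**Step 7**
Reactants: 14 allyl 2,4-dihydroxy-3,5,6-trimethylbenzoate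
Product: 15 allyl 2,4-bis(benzyloxy)-3,5,6-trimethylbenzoate
Conditions: BnBr (3 equiv), K2CO3 (4 equiv), DMF, 60 °C, 12 h
Reagents that add atoms: benzyl bromide, BrCc1ccccc1
Why: Williamson ether synthesis in a dipolar aprotic solvent with excess halide and gentle heating alkylates both the free 4-OH and the hydrogen-bonded 2-OH, and the allyl ester is inert to carbonate.

**Step 8**
Reactants: 15 allyl 2,4-bis(benzyloxy)-3,5,6-trimethylbenzoate
Product: 16 2,4-bis(benzyloxy)-3,5,6-trimethylbenzoic acid (ring A unit)
Conditions: Pd(PPh3)4 (3 mol%), N-methylaniline (3 equiv), THF, rt; 1 M HCl wash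
Reagents that add atoms: none
Why: In this Tsuji–Trost deallylation zerovalent palladium ionises the allyl–oxygen bond far from the hindered carbonyl and the π-allyl complex is trapped by the amine, so the acid is freed without the forcing saponification a mesitoate-type ester would need.

**Step 9**
Reactants: 16 2,4-bis(benzyloxy)-3,5,6-trimethylbenzoic acid; 14 allyl 2,4-dihydroxy-3,5,6-trimethylbenzoate
Product: 18 allyl 4-{[2,4-bis(benzyloxy)-3,5,6-trimethylbenzoyl]oxy}-2-hydroxy-3,5,6-trimethylbenzoate, via mixed trifluoroacetic anhydride of ring A acid 17 (not isolated)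
Conditions: (CF3CO)2O (4 equiv), toluene, 0 °C to rt, 12 h; aq. NaHCO3 work-up
Reagents that add atoms: none
Why: In this mixed-anhydride depside esterification the trifluoroacetic mixed anhydride of an electron-rich di-ortho-substituted acid reacts through acylium character and is therefore insensitive to hindrance, and only the 4-OH of 14 is acylated because the 2-OH is tied up in a hydrogen bond to the ester carbonyl.

**Step 10**
Reactants: 18 allyl 4-{[2,4-bis(benzyloxy)-3,5,6-trimethylbenzoyl]oxy}-2-hydroxy-3,5,6-trimethylbenzoate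
Product: 19 allyl 2-(benzyloxy)-4-{[2,4-bis(benzyloxy)-3,5,6-trimethylbenzoyl]oxy}-3,5,6-trimethylbenzoate
Conditions: BnBr (1.5 equiv), K2CO3 (2 equiv), DMF, 50 °C, 8 h
Reagents that add atoms: benzyl bromide, BrCc1ccccc1
Why: Williamson etherification caps the last free phenol so that the next acid activation has no internal nucleophile, and the di-ortho-substituted depside carbonyl is too shielded for carbonate or phenoxide to attack (acyl migration to the meta oxygen is geometrically impossible).

**Step 11**
Reactants: 19 allyl 2-(benzyloxy)-4-{[2,4-bis(benzyloxy)-3,5,6-trimethylbenzoyl]oxy}-3,5,6-trimethylbenzoate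
Product: 20 2-(benzyloxy)-4-{[2,4-bis(benzyloxy)-3,5,6-trimethylbenzoyl]oxy}-3,5,6-trimethylbenzoic acid (AB acid)
Conditions: Pd(PPh3)4 (5 mol%), N-methylaniline (3 equiv), THF, rt; 1 M HCl wash
Reagents that add atoms: none
Why: This Tsuji–Trost deallylation under neutral conditions uses a weakly acyl-philic amine as allyl acceptor and leaves the benzyl ethers and the aryl ester untouched.

**Step 12**
Reactants: 13 2,4-dihydroxy-3,5,6-trimethylbenzoic acid
Product: 21 2,4,5-trimethylbenzene-1,3-diol
Conditions: 1 M aq. HCl–1,4-dioxane 1:1, reflux, N2, 3 h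
Reagents that add atoms: none
Why: Protodecarboxylation by ipso-protonation is very easy here because the carboxyl-bearing carbon is ortho and para to two hydroxyl groups and loss of CO2 relieves steric strain, and acid under nitrogen avoids the air oxidation such resorcinols suffer in base.

**Step 13**
Reactants: 21 2,4,5-trimethylbenzene-1,3-diol
Product: 22 3-[(tert-butyldiphenylsilyl)oxy]-2,5,6-trimethylphenol (ring C unit)
Conditions: TBDPSCl (1.0 equiv), imidazole (2.2 equiv), CH2Cl2, 0 °C to rt
Reagents that add atoms: tert-butyldiphenylsilyl chloride, CC(C)(C)[Si](Cl)(c1ccccc1)c1ccccc1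
Why: In this sterically controlled monosilylation the very bulky chlorosilane reacts with the OH that has only one ortho methyl much faster than with the OH flanked by two buttressed methyls, which leaves free exactly the hindered OH that has to be acylated.

**Step 14**
Reactants: 20 AB acid; 22 3-[(tert-butyldiphenylsilyl)oxy]-2,5,6-trimethylphenol
Product: 24 3-[(tert-butyldiphenylsilyl)oxy]-2,5,6-trimethylphenyl 2-(benzyloxy)-4-{[2,4-bis(benzyloxy)-3,5,6-trimethylbenzoyl]oxy}-3,5,6-trimethylbenzoate, via mixed trifluoroacetic anhydride of AB acid 23 (not isolated)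
Conditions: 20, (CF3CO)2O (5 equiv), toluene, rt, 30 min; then 22 (1.2 equiv), rt to 40 °C, 24 h
Reagents that add atoms: none
Why: This is the same mixed-anhydride (acylium-type) depside esterification as in step 9, in which the only nucleophilic oxygen present is the free OH of 22, the single ring C–H is shielded by the neighbouring silyl ether and methyl group, and aryl benzyl ethers, the aryl silyl ether and the existing depside bond all tolerate trifluoroacetic acid in toluene.

**Step 15**
Reactants: 24 silyl-protected tridepside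
Product: 25 3-hydroxy-2,5,6-trimethylphenyl 2-(benzyloxy)-4-{[2,4-bis(benzyloxy)-3,5,6-trimethylbenzoyl]oxy}-3,5,6-trimethylbenzoate
Conditions: Bu4NF (1.1 equiv), AcOH (1.2 equiv), THF, 0 °C, 30 min
Reagents that add atoms: none
Why: Fluoride-induced desilylation of an aryl silyl ether is fast at 0 °C, and the acetic acid buffer protonates the phenoxide at once so the hindered aryl esters are not transacylated.

**Step 16**
Reactants: 25 tri-O-benzyl tridepside
Product: 26 thielavin Z8, 3-hydroxy-2,5,6-trimethylphenyl 4-[(2,4-dihydroxy-3,5,6-trimethylbenzoyl)oxy]-2-hydroxy-3,5,6-trimethylbenzoate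
Conditions: H2 (1 atm), 10% Pd/C, EtOAc, rt
Reagents that add atoms: none
Why: Catalytic hydrogenolysis cleaves the three benzyl–oxygen bonds under neutral conditions that leave depside esters untouched, so the polyphenol is obtained by filtration and evaporation alone.

**Compound list**
1 | pentan-3-one | CCC(=O)CC | starting material
2 | acetaldehyde | CC=O | starting material
3 | lithium pent-2-en-3-olate (E/Z mixture, formed in the flask) | [Li+].CC=C([O-])CC | intermediate
4 | 5-hydroxy-4-methylhexan-3-one (racemic syn/anti mixture) | CCC(=O)C(C)C(C)O | intermediate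
5 | 3-methyl-4-oxohexan-2-yl methanesulfonate (diastereomer mixture, formed in the flask) | CCC(=O)C(C)C(C)OS(C)(=O)=O | intermediate
6 | (E)-4-methylhex-4-en-3-one | C/C=C(\C)C(=O)CC | intermediate
7 | dimethyl malonate | COC(=O)CC(=O)OC | starting material
8 | dimethyl 2-(3-methyl-4-oxohexan-2-yl)propanedioate (diastereomer mixture, formed in the flask) | CCC(=O)C(C)C(C)C(C(=O)OC)C(=O)OC | intermediate
9 | methyl 3,5,6-trimethyl-2,4-dioxocyclohexane-1-carboxylate (diastereomer/enol mixture) | COC(=O)C1C(C)C(C)C(=O)C(C)C1=O | intermediate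
10 | methyl 3-bromo-3,5,6-trimethyl-2,4-dioxocyclohexane-1-carboxylate (diastereomer mixture, formed in the flask) | COC(=O)C1C(C)C(C)C(=O)C(C)(Br)C1=O | intermediate
11 | methyl 2,4-dihydroxy-3,5,6-trimethylbenzoate | COC(=O)c1c(C)c(C)c(O)c(C)c1O | intermediate
12 | 2,4-dihydroxy-3,5,6-trimethylbenzoylium hydrogen sulfate (formed in the flask) | Cc1c(C)c(C#[O+])c(O)c(C)c1O.OS(=O)(=O)[O-] | intermediate
13 | 2,4-dihydroxy-3,5,6-trimethylbenzoic acid | Cc1c(C)c(C(=O)O)c(O)c(C)c1O | intermediate
14 | allyl 2,4-dihydroxy-3,5,6-trimethylbenzoate | C=CCOC(=O)c1c(C)c(C)c(O)c(C)c1O | intermediate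
15 | allyl 2,4-bis(benzyloxy)-3,5,6-trimethylbenzoate | C=CCOC(=O)c1c(C)c(C)c(OCc2ccccc2)c(C)c1OCc1ccccc1 | intermediate
16 | 2,4-bis(benzyloxy)-3,5,6-trimethylbenzoic acid | OC(=O)c1c(C)c(C)c(OCc2ccccc2)c(C)c1OCc1ccccc1 | intermediate
17 | 2,4-bis(benzyloxy)-3,5,6-trimethylbenzoic trifluoroacetic anhydride (formed in the flask) | FC(F)(F)C(=O)OC(=O)c1c(C)c(C)c(OCc2ccccc2)c(C)c1OCc1ccccc1 | intermediate
18 | allyl 4-{[2,4-bis(benzyloxy)-3,5,6-trimethylbenzoyl]oxy}-2-hydroxy-3,5,6-trimethylbenzoate | C=CCOC(=O)c1c(C)c(C)c(OC(=O)c2c(C)c(C)c(OCc3ccccc3)c(C)c2OCc2ccccc2)c(C)c1O | intermediate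
19 | allyl 2-(benzyloxy)-4-{[2,4-bis(benzyloxy)-3,5,6-trimethylbenzoyl]oxy}-3,5,6-trimethylbenzoate | C=CCOC(=O)c1c(C)c(C)c(OC(=O)c2c(C)c(C)c(OCc3ccccc3)c(C)c2OCc2ccccc2)c(C)c1OCc1ccccc1 | intermediate
20 | 2-(benzyloxy)-4-{[2,4-bis(benzyloxy)-3,5,6-trimethylbenzoyl]oxy}-3,5,6-trimethylbenzoic acid | OC(=O)c1c(C)c(C)c(OC(=O)c2c(C)c(C)c(OCc3ccccc3)c(C)c2OCc2ccccc2)c(C)c1OCc1ccccc1 | intermediate
21 | 2,4,5-trimethylbenzene-1,3-diol | Cc1cc(O)c(C)c(O)c1C | intermediate
22 | 3-[(tert-butyldiphenylsilyl)oxy]-2,5,6-trimethylphenol | Cc1cc(O[Si](c2ccccc2)(c2ccccc2)C(C)(C)C)c(C)c(O)c1C | intermediate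
23 | mixed trifluoroacetic anhydride of acid 20 (formed in the flask) | FC(F)(F)C(=O)OC(=O)c1c(C)c(C)c(OC(=O)c2c(C)c(C)c(OCc3ccccc3)c(C)c2OCc2ccccc2)c(C)c1OCc1ccccc1 | intermediate
24 | 3-[(tert-butyldiphenylsilyl)oxy]-2,5,6-trimethylphenyl 2-(benzyloxy)-4-{[2,4-bis(benzyloxy)-3,5,6-trimethylbenzoyl]oxy}-3,5,6-trimethylbenzoate | Cc1cc(O[Si](c2ccccc2)(c2ccccc2)C(C)(C)C)c(C)c(OC(=O)c2c(C)c(C)c(OC(=O)c3c(C)c(C)c(OCc4ccccc4)c(C)c3OCc3ccccc3)c(C)c2OCc2ccccc2)c1C | intermediate
25 | 3-hydroxy-2,5,6-trimethylphenyl 2-(benzyloxy)-4-{[2,4-bis(benzyloxy)-3,5,6-trimethylbenzoyl]oxy}-3,5,6-trimethylbenzoate | Cc1cc(O)c(C)c(OC(=O)c2c(C)c(C)c(OC(=O)c3c(C)c(C)c(OCc4ccccc4)c(C)c3OCc3ccccc3)c(C)c2OCc2ccccc2)c1C | intermediate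
26 | thielavin Z8 (achiral) | Cc1cc(O)c(C)c(OC(=O)c2c(C)c(C)c(OC(=O)c3c(C)c(C)c(O)c(C)c3O)c(C)c2O)c1C | target

**Step count**
Total steps: 16. Longest linear sequence: 14 (steps 1–11, 14, 15, 16). Steps 12 and 13 form a two-step branch from 13.

**Three steps most likely to fail**

**Step 3.** The acceptor carries both an α- and a β-methyl group, so the Michael addition may be slow or may stay on the side of the reactants. The fallback sets out from 7 and comes back at 11. It uses the unhindered commercial acceptor (E)-hex-4-en-3-one (C/C=C/C(=O)CC) and adds the missing C5 methyl after aromatisation.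
- With NaOMe in refluxing MeOH, 7 and the hexenone give dimethyl 2-(4-oxohexan-2-yl)propanedioate F1. This closes in the same pot to methyl 3,6-dimethyl-2,4-dioxocyclohexane-1-carboxylate F2.
- SO2Cl2 in CH2Cl2 at 0 °C gives methyl 3-chloro-3,6-dimethyl-2,4-dioxocyclohexane-1-carboxylate F3.
- LiCl in DMF at 120 °C dehydrochlorinates F3 to methyl 2,4-dihydroxy-3,6-dimethylbenzoate F4.
- Rieche formylation (Cl2CHOMe, TiCl4, CH2Cl2, −10 to 0 °C) can only strike the one free position and gives methyl 5-formyl-2,4-dihydroxy-3,6-dimethylbenzoate F5.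
- Hydrogenolysis of the electron-rich aryl aldehyde (H2, 10% Pd/C, AcOH, 50 °C) turns the formyl group into methyl and delivers 11.

**Step 4.** The tertiary bromide between two carbonyl groups can act as a bromine donor instead of eliminating, or the polymethylphenol formed can be brominated at a benzylic position. The fallback sets out from 9 and comes back at 11, and it avoids halogen altogether.
- Compound 9 is treated with Ac2O and conc. H2SO4 (1.5 equiv) at 0 to 50 °C. This is an oxidative aromatisation in which the enol acetates are C-sulfonated and lose SO2, so sulfuric acid is the oxidant. It gives methyl 2,4-diacetoxy-3,5,6-trimethylbenzoate F6.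
- Methanolysis of the two unhindered acetates (K2CO3, MeOH, rt) leaves the shielded methyl benzoate intact and gives 11.

**Step 14.** A di-ortho-substituted acid has to meet a di-ortho-substituted phenol whose ring still carries one activated C–H. Slow O-acylation may therefore lose out to Friedel–Crafts acylation or trifluoroacetylation. The fallback sets out from 20 and comes back at 25. Ring C is brought in as the allyl ester 14, in which the later C–H position is blocked by the carboxylate and the regiochemistry is fixed by the hydrogen-bonded 2-OH, as in step 9.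
- Acid 20 is activated with (CF3CO)2O in toluene (via 23) and acylates the 4-OH of 14. This gives allyl 4-{[2-(benzyloxy)-4-{[2,4-bis(benzyloxy)-3,5,6-trimethylbenzoyl]oxy}-3,5,6-trimethylbenzoyl]oxy}-2-hydroxy-3,5,6-trimethylbenzoate F7.
- Pd(PPh3)4 and N-methylaniline in THF free 4-{[2-(benzyloxy)-4-{[2,4-bis(benzyloxy)-3,5,6-trimethylbenzoyl]oxy}-3,5,6-trimethylbenzoyl]oxy}-2-hydroxy-3,5,6-trimethylbenzoic acid F8.
- Protodecarboxylation of this crowded salicylic acid (Ag2CO3 10 mol%, AcOH 10 mol%, DMSO, 110 °C) gives 25.
- Steps 12, 13 and 15 are then not needed.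

**Further compounds**
F1 | step 3 | dimethyl 2-(4-oxohexan-2-yl)propanedioate (racemic) | CCC(=O)CC(C)C(C(=O)OC)C(=O)OC
F2 | step 3 | methyl 3,6-dimethyl-2,4-dioxocyclohexane-1-carboxylate (diastereomer/enol mixture) | COC(=O)C1C(C)CC(=O)C(C)C1=O
F3 | step 3 | methyl 3-chloro-3,6-dimethyl-2,4-dioxocyclohexane-1-carboxylate (diastereomer mixture) | COC(=O)C1C(C)CC(=O)C(C)(Cl)C1=O
F4 | step 3 | methyl 2,4-dihydroxy-3,6-dimethylbenzoate | COC(=O)c1c(C)cc(O)c(C)c1O
F5 | step 3 | methyl 5-formyl-2,4-dihydroxy-3,6-dimethylbenzoate | COC(=O)c1c(C)c(C=O)c(O)c(C)c1O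
F6 | step 4 | methyl 2,4-diacetoxy-3,5,6-trimethylbenzoate | COC(=O)c1c(C)c(C)c(OC(C)=O)c(C)c1OC(C)=O
F7 | step 14 | allyl 4-{[2-(benzyloxy)-4-{[2,4-bis(benzyloxy)-3,5,6-trimethylbenzoyl]oxy}-3,5,6-trimethylbenzoyl]oxy}-2-hydroxy-3,5,6-trimethylbenzoate | C=CCOC(=O)c1c(C)c(C)c(OC(=O)c2c(C)c(C)c(OC(=O)c3c(C)c(C)c(OCc4ccccc4)c(C)c3OCc3ccccc3)c(C)c2OCc2ccccc2)c(C)c1O
F8 | step 14 | 4-{[2-(benzyloxy)-4-{[2,4-bis(benzyloxy)-3,5,6-trimethylbenzoyl]oxy}-3,5,6-trimethylbenzoyl]oxy}-2-hydroxy-3,5,6-trimethylbenzoic acid | OC(=O)c1c(C)c(C)c(OC(=O)c2c(C)c(C)c(OC(=O)c3c(C)c(C)c(OCc4ccccc4)c(C)c3OCc3ccccc3)c(C)c2OCc2ccccc2)c(C)c1O
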